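**Strategy.** Everything rests on closing ring C of unit 1 (the eriodictyol half) at the aryl ether bond O1–C8a, not at O1–C2. Ring A arrives as a 2-fluoro-4,6-bis(benzyloxy)phenyl ketone; C2 and C3 are set in an open-chain syn aldol, and both C4 carbonyls are then parked as carbinols. The key step exploits that C8a of ring A, meta to the C5 and C7 oxygens, can be reached from the C2 oxygen through a six-membered transition state: the C2 alkoxide displaces fluoride from C8a by intramolecular SNAr, touching neither stereocentre, so the contra-thermodynamic 2,3-cis array is carried intact into ring C. The precursor is a fluoroarene triol; double oxidation and hydrogenolysis finish.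

Key step: step 9

Remark on numbering and stereochemistry: flavanone numbering is used; unprimed atoms belong to unit 1 (linked through C3), double-primed atoms to unit 2 (the naringenin half, linked through C8″). The target SMILES encodes a 2,3-cis unit 1 (2R,3R) and 2″S.
Assumption: the antipodes of the two chiral controllers (bisphosphine in step 3, diazaborolidine in step 7) are assigned by analogy and would be confirmed on a model; exchanging an antipode changes nothing else in the route.

Step 1
Reactants: 1 1-[2,4-bis(benzyloxy)-6-hydroxyphenyl]ethan-1-one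
Product: 2 1-[4,6-bis(benzyloxy)-3-bromo-2-hydroxyphenyl]ethan-1-one
Conditions: NBS (1.0 equiv), CH2Cl2, 0 °C
Reagents that add atoms: N-bromosuccinimide, O=C1CCC(=O)N1Br
Why: Electrophilic aromatic bromination of the chelated phenol should go to C3, ortho to the free hydroxyl and para to the 6-benzyloxy group, which is less hindered than C5 between the two benzyloxy groups.

Step 2
Reactants: 2 1-[4,6-bis(benzyloxy)-3-bromo-2-hydroxyphenyl]ethan-1-one
Product: 4 5,7-bis(benzyloxy)-8-bromo-4H-chromen-4-one, via enaminone 3 (not isolated)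
Conditions: Me2NCH(OMe)2, toluene, 95 °C; then conc. HCl, CH2Cl2, 40 °C
Reagents that add atoms: N,N-dimethylformamide dimethyl acetal, COC(OC)N(C)C
Why: Condensation of the methyl ketone with the amide acetal and acid-promoted conjugate addition of the phenol with loss of dimethylamine is the standard enaminone chromone annulation, and it places the bromine at C8.

Step 3
Reactants: 4 5,7-bis(benzyloxy)-8-bromo-4H-chromen-4-one; 5 [4-(benzyloxy)phenyl]boronic acid
Product: 6 (2S)-5,7-bis(benzyloxy)-2-[4-(benzyloxy)phenyl]-8-bromochroman-4-one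
Conditions: [Rh(OH)(cod)]2 (3 mol %), MeO-F12-BIPHEP (antipode giving 2S), 5 (2 equiv), toluene–H2O, 40 °C
Reagents that add atoms: none
Why: Rhodium-catalysed asymmetric 1,4-addition of the arylboronic acid to the chromone (Hayashi–Miyaura reaction) should set C2″ as S by ligand-controlled facial delivery of the aryl group, the aryl bromide being inert to the rhodium catalyst.

Step 4
Reactants: 7 5-fluorobenzene-1,3-diol
Product: 9 1-(2-fluoro-4,6-dihydroxyphenyl)ethan-1-one, via ketiminium chloride 8 (not isolated)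
Conditions: MeCN, ZnCl2 (cat.), HCl (g), Et2O, 0 °C; then H2O, 100 °C
Reagents that add atoms: acetonitrile, CC#N; water, O
Why: Houben–Hoesch acylation of the resorcinol should occur para to one hydroxyl and ortho to the other (the position next to fluorine), as in resorcinol itself, and hydrolysis of the ketiminium salt gives the ketone.

Step 5
Reactants: 9 1-(2-fluoro-4,6-dihydroxyphenyl)ethan-1-one
Product: 10 1-[2,4-bis(benzyloxy)-6-fluorophenyl]ethan-1-one
Conditions: BnBr (2.3 equiv), K2CO3, DMF, 60 °C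
Reagents that add atoms: benzyl bromide, BrCc1ccccc1
Why: Williamson etherification of both phenols, the chelated ortho phenol needing the gentle heating.

Step 6
Reactants: 10 1-[2,4-bis(benzyloxy)-6-fluorophenyl]ethan-1-one; 6 (2S)-5,7-bis(benzyloxy)-2-[4-(benzyloxy)phenyl]-8-bromochroman-4-one
Product: 12 (2S)-5,7-bis(benzyloxy)-2-[4-(benzyloxy)phenyl]-8-{2-[2,4-bis(benzyloxy)-6-fluorophenyl]-2-oxoethyl}chroman-4-one, via silyl enol ether 11 (not isolated)
Conditions: Me3SiOTf, Et3N, CH2Cl2, 0 °C; then 6, Pd(OAc)2 (5 mol %), P(t-Bu)3 (10 mol %), Bu3SnF (1.5 equiv), toluene, 85 °C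
Reagents that add atoms: none
Why: Palladium-catalysed α-arylation of the silyl enol ether through its tin enolate (Buchwald–Hartwig-type α-arylation under fluoride activation) runs without free base, so the base-labile C2″ centre of the flavanone is not touched and the methyl ketone is arylated once only.

Step 7
Reactants: 12 (2S)-5,7-bis(benzyloxy)-2-[4-(benzyloxy)phenyl]-8-{2-[2,4-bis(benzyloxy)-6-fluorophenyl]-2-oxoethyl}chroman-4-one; 13 3,4-bis(benzyloxy)benzaldehyde
Product: 15 syn aldol (1R,2R)-β-hydroxy ketone (full name in the list), via boron enolate 14 (not isolated)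
Conditions: (4S,5S)-2-bromo-4,5-diphenyl-1,3-bis(p-tolylsulfonyl)-1,3,2-diazaborolidine (1.3 equiv), i-Pr2NEt, CH2Cl2, −78 °C; then 13, −78 → −40 °C; MeOH, pH 7 buffer
Reagents that add atoms: none
Why: Enantioselective boron aldol reaction in which amine-mediated enolisation of the most acidic, benzylic α-methylene gives the Z(O) boron enolate, whose chair Zimmerman–Traxler transition state should deliver the syn adduct while the C2-symmetric sulfonamide ligand selects the enolate face and so fixes C2 and C3 as R,R.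

Step 8
Reactants: 15 syn aldol (1R,2R)-β-hydroxy ketone
Product: 16 fluoroarene triol (full name in the list)
Conditions: Zn(BH4)2, Et2O–THF, −20 → 0 °C; aq. NH4Cl
Reagents that add atoms: none
Why: Chelation-controlled hydride reduction with neutral Zn(BH4)2 should convert both ketones into carbinols without base, so the epimerisable C3 and the retro-aldol-prone β-hydroxy ketone survive; the new C4 (1,3-syn) and C4″ (2,4-cis) centres are drawn as the expected major epimers and are inconsequential because both are oxidised again in step 10.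

Step 9
Reactants: 16 fluoroarene triol
Product: 17 2,3-cis bis(flavan-4-ol) (full name in the list)
Conditions: KN(SiMe3)2 (3.5 equiv), 18-crown-6, THF–DMPU, 0 → 70 °C
Reagents that add atoms: none
Why: The base converts the three carbinols of 16 into potassium alkoxides, and the C2 alkoxide adds to C8a ipso to fluorine to give a Meisenheimer σ-complex that is stabilised inductively by the meta benzyloxy groups at C5 and C7 and collapses with loss of fluoride (addition–elimination SNAr). The closest known reaction type is the intramolecular alkoxide/fluoroarene SNAr etherification used to form the pyran ring of flavans from 2-fluoro-4,6-dialkoxyphenyl carbinols. Ring C of unit 1 is the only ring closed, in a 6-exo-trig mode at C8a, and O1–C8a is the only bond formed. No stereocentre is created: the C2–O and C3–C bonds are never broken, so the syn relationship set in step 7 is transferred with retention into the 2,3-cis ring (the C3 label changes from R to S in 17 only because the CIP priorities change). The step needs chemoselectivity among three alkoxides and freedom from base-induced scrambling; the first is secured by ring size (the C4 alkoxide could only form a four-membered ring and the C4″ alkoxide a nine-membered one, and fluorine is the only nucleofuge on an sp2 carbon), the second by the absence of any carbonyl group, which rules out retro-aldol cleavage, C3 epimerisation and retro-oxa-Michael opening of unit 2.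

Step 10
Reactants: 17 2,3-cis bis(flavan-4-ol)
Product: 18 heptabenzyl 2,3-cis bis-flavanone (full name in the list)
Conditions: Dess–Martin periodinane (3 equiv), NaHCO3, CH2Cl2, 0 °C → rt
Reagents that add atoms: none
Why: Dess–Martin oxidation of both benzylic carbinols under bicarbonate buffering should restore the two C4 carbonyls without enolising the now epimerisable C3–H, so the kinetic 2,3-cis arrangement is kept.

Step 11
Reactants: 18 heptabenzyl 2,3-cis bis-flavanone
Product: 19 target CNP0105436.1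
Conditions: H2 (1 atm), Pd on carbon (10 %), EtOAc–MeOH, rt
Reagents that add atoms: none
Why: Neutral catalytic hydrogenolysis should cleave the seven benzyl ethers with no acid or base present that could epimerise C3 or open either pyranone ring.

**Compound list**

1 | 1-[2,4-bis(benzyloxy)-6-hydroxyphenyl]ethan-1-one | CC(=O)c1c(O)cc(OCc2ccccc2)cc1OCc1ccccc1 | starting material
2 | 1-[4,6-bis(benzyloxy)-3-bromo-2-hydroxyphenyl]ethan-1-one | CC(=O)c1c(O)c(Br)c(OCc2ccccc2)cc1OCc1ccccc1 | intermediate
3 | (E)-1-[4,6-bis(benzyloxy)-3-bromo-2-hydroxyphenyl]-3-(dimethylamino)prop-2-en-1-one | CN(C)/C=C/C(=O)c1c(O)c(Br)c(OCc2ccccc2)cc1OCc1ccccc1 | intermediate (not isolated)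
4 | 5,7-bis(benzyloxy)-8-bromo-4H-chromen-4-one | O=C1C=COc2c1c(OCc1ccccc1)cc(OCc1ccccc1)c2Br | intermediate
5 | [4-(benzyloxy)phenyl]boronic acid | OB(O)c1ccc(OCc2ccccc2)cc1 | starting material
6 | (2S)-5,7-bis(benzyloxy)-2-[4-(benzyloxy)phenyl]-8-bromochroman-4-one | O=C1C[C@@H](c2ccc(OCc3ccccc3)cc2)Oc2c1c(OCc1ccccc1)cc(OCc1ccccc1)c2Br | intermediate
7 | 5-fluorobenzene-1,3-diol | Oc1cc(O)cc(F)c1 | starting material
8 | 1-(2-fluoro-4,6-dihydroxyphenyl)ethan-1-iminium chloride | CC(=[NH2+])c1c(O)cc(O)cc1F.[Cl-] | intermediate (not isolated)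
9 | 1-(2-fluoro-4,6-dihydroxyphenyl)ethan-1-one | CC(=O)c1c(O)cc(O)cc1F | intermediate
10 | 1-[2,4-bis(benzyloxy)-6-fluorophenyl]ethan-1-one | CC(=O)c1c(OCc2ccccc2)cc(OCc2ccccc2)cc1F | intermediate
11 | {1-[2,4-bis(benzyloxy)-6-fluorophenyl]ethenyloxy}trimethylsilane | C=C(O[Si](C)(C)C)c1c(OCc2ccccc2)cc(OCc2ccccc2)cc1F | intermediate (not isolated)
12 | (2S)-5,7-bis(benzyloxy)-2-[4-(benzyloxy)phenyl]-8-{2-[2,4-bis(benzyloxy)-6-fluorophenyl]-2-oxoethyl}chroman-4-one | O=C1C[C@@H](c2ccc(OCc3ccccc3)cc2)Oc2c1c(OCc1ccccc1)cc(OCc1ccccc1)c2CC(=O)c1c(OCc2ccccc2)cc(OCc2ccccc2)cc1F | intermediate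
13 | 3,4-bis(benzyloxy)benzaldehyde | O=Cc1ccc(OCc2ccccc2)c(OCc2ccccc2)c1 | starting material
14 | Z(O) boron enolate of 12: (2S)-5,7-bis(benzyloxy)-2-[4-(benzyloxy)phenyl]-8-[(Z)-2-[2,4-bis(benzyloxy)-6-fluorophenyl]-2-{[(4S,5S)-4,5-diphenyl-1,3-bis(4-methylbenzenesulfonyl)-1,3,2-diazaborolidin-2-yl]oxy}ethenyl]chroman-4-one | O=C1C[C@@H](c2ccc(OCc3ccccc3)cc2)Oc2c1c(OCc1ccccc1)cc(OCc1ccccc1)c2/C=C(\OB1N(S(=O)(=O)c2ccc(C)cc2)[C@@H](c2ccccc2)[C@H](c2ccccc2)N1S(=O)(=O)c1ccc(C)cc1)c1c(OCc2ccccc2)cc(OCc2ccccc2)cc1F | intermediate (not isolated)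
15 | (2S)-5,7-bis(benzyloxy)-2-[4-(benzyloxy)phenyl]-8-{(1R,2R)-1-[3,4-bis(benzyloxy)phenyl]-3-[2,4-bis(benzyloxy)-6-fluorophenyl]-1-hydroxy-3-oxopropan-2-yl}chroman-4-one (syn aldol) | O=C1C[C@@H](c2ccc(OCc3ccccc3)cc2)Oc2c1c(OCc1ccccc1)cc(OCc1ccccc1)c2[C@@H](C(=O)c1c(OCc2ccccc2)cc(OCc2ccccc2)cc1F)[C@@H](O)c1ccc(OCc2ccccc2)c(OCc2ccccc2)c1 | intermediate
16 | (2S,4S)-5,7-bis(benzyloxy)-2-[4-(benzyloxy)phenyl]-8-{(1R,2R,3S)-1-[3,4-bis(benzyloxy)phenyl]-3-[2,4-bis(benzyloxy)-6-fluorophenyl]-1,3-dihydroxypropan-2-yl}chroman-4-ol (major C4/C4″ epimer drawn) | O[C@H]1C[C@@H](c2ccc(OCc3ccccc3)cc2)Oc2c1c(OCc1ccccc1)cc(OCc1ccccc1)c2[C@@H]([C@H](O)c1c(OCc2ccccc2)cc(OCc2ccccc2)cc1F)[C@@H](O)c1ccc(OCc2ccccc2)c(OCc2ccccc2)c1 | intermediate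
17 | (2R,3S,4S)-5,7-bis(benzyloxy)-2-[3,4-bis(benzyloxy)phenyl]-3-{(2S,4S)-5,7-bis(benzyloxy)-2-[4-(benzyloxy)phenyl]-4-hydroxychroman-8-yl}chroman-4-ol (2,3-cis) | O[C@H]1C[C@@H](c2ccc(OCc3ccccc3)cc2)Oc2c1c(OCc1ccccc1)cc(OCc1ccccc1)c2[C@H]1[C@H](O)c2c(OCc3ccccc3)cc(OCc3ccccc3)cc2O[C@H]1c1ccc(OCc2ccccc2)c(OCc2ccccc2)c1 | intermediate
18 | (2R,3R)-5,7-bis(benzyloxy)-2-[3,4-bis(benzyloxy)phenyl]-3-{(2S)-5,7-bis(benzyloxy)-2-[4-(benzyloxy)phenyl]-4-oxochroman-8-yl}chroman-4-one (2,3-cis) | O=C1C[C@@H](c2ccc(OCc3ccccc3)cc2)Oc2c1c(OCc1ccccc1)cc(OCc1ccccc1)c2[C@H]1C(=O)c2c(OCc3ccccc3)cc(OCc3ccccc3)cc2O[C@H]1c1ccc(OCc2ccccc2)c(OCc2ccccc2)c1 | intermediate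
19 | (2R,3R)-2-(3,4-dihydroxyphenyl)-5,7-dihydroxy-3-[(2S)-5,7-dihydroxy-2-(4-hydroxyphenyl)-4-oxochroman-8-yl]chroman-4-one (CNP0105436.1) | O=C1C[C@@H](c2ccc(O)cc2)Oc2c1c(O)cc(O)c2[C@H]1C(=O)c2c(O)cc(O)cc2O[C@H]1c1ccc(O)c(O)c1 | target

**Step count.** Total: 11 steps. Longest linear sequence: 9 steps (1, 2, 3, 6, 7, 8, 9, 10, 11).

**Steps most likely to fail**

Step 9. The two meta benzyloxy groups may activate C8a too weakly, so that at the temperature needed alkoxide attack on benzylic CH2 groups (debenzylation) or intermolecular substitution outruns the six-membered ring closure. Fallback, setting out from 15 and returning at 18: the closure is run at the ketone oxidation level, where the C4 carbonyl activates C8a for a classical SNAr (K2CO3, DMF, rt, short contact time). Under this equilibrating base the product should be mainly the 2,3-trans heptabenzyl bis-flavanone F1. Both ketones are then converted with Me3SiOTf/Et3N into the bis(trimethylsilyl enol ether) F2. Kinetic protonation (Bu4NF, AcOH, THF, −78 °C), anti to the pseudoaxial C2 aryl group, should re-set C3 and give 2,3-cis 18.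

Step 7. Enolisation of the hindered aryl benzyl ketone by the bulky boron reagent may be slow, the unit 2 ketone may compete for the reagent, facial control by the ligand may be poor, or the adduct may revert by retro-aldol on work-up. Fallback, setting out from 12 and returning at 15: 12 is C-acylated by soft enolisation (MgBr2·OEt2, i-Pr2NEt, 3,4-bis(benzyloxy)benzoyl chloride, CH2Cl2) to the 2-aryl-1,3-diketone F3. Its less hindered 3,4-bis(benzyloxy)benzoyl carbonyl is then reduced by Noyori-type asymmetric transfer hydrogenation with dynamic kinetic resolution (RuCl(p-cymene)[TsDPEN], antipode giving the 1R carbinol, HCO2H–Et3N), C3 racemising rapidly through the enol. The syn/anti preference of this reduction is not certain and would be checked first on a model diketone.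

Step 6. Oxidative addition and transmetalation at the doubly ortho-oxygenated C8″ bromide may be slow, so that protodesilylation of the enol ether and hydrodebromination win. Fallback, setting out from 4 and 10 and returning at 12: ketone 10 is arylated with bromochromone 4 under Buchwald–Hartwig α-arylation conditions (Pd2(dba)3, Xantphos, K3PO4, toluene, 90 °C). This is safe at that stage because the chromone has neither an enolisable position nor a stereocentre, and it gives 5,7-bis(benzyloxy)-8-{2-[2,4-bis(benzyloxy)-6-fluorophenyl]-2-oxoethyl}-4H-chromen-4-one F4. The rhodium-catalysed asymmetric 1,4-addition of 5 (conditions of step 3) is then run on F4 and gives 12.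

**Further compounds**

F1 | step 9 | (2R,3S)-5,7-bis(benzyloxy)-2-[3,4-bis(benzyloxy)phenyl]-3-{(2S)-5,7-bis(benzyloxy)-2-[4-(benzyloxy)phenyl]-4-oxochroman-8-yl}chroman-4-one (2,3-trans epimer of 18) | O=C1C[C@@H](c2ccc(OCc3ccccc3)cc2)Oc2c1c(OCc1ccccc1)cc(OCc1ccccc1)c2[C@@H]1C(=O)c2c(OCc3ccccc3)cc(OCc3ccccc3)cc2O[C@H]1c1ccc(OCc2ccccc2)c(OCc2ccccc2)c1
F2 | step 9 | (2S)-5,7-bis(benzyloxy)-2-[3,4-bis(benzyloxy)phenyl]-3-{(2S)-5,7-bis(benzyloxy)-2-[4-(benzyloxy)phenyl]-4-[(trimethylsilyl)oxy]-2H-chromen-8-yl}-4-[(trimethylsilyl)oxy]-2H-chromene (C2 geometry as in 18, label changed by priority) | C[Si](C)(C)OC1=C[C@@H](c2ccc(OCc3ccccc3)cc2)Oc2c1c(OCc1ccccc1)cc(OCc1ccccc1)c2C1=C(O[Si](C)(C)C)c2c(OCc3ccccc3)cc(OCc3ccccc3)cc2O[C@H]1c1ccc(OCc2ccccc2)c(OCc2ccccc2)c1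
F3 | step 7 | (2S)-5,7-bis(benzyloxy)-2-[4-(benzyloxy)phenyl]-8-{1-[3,4-bis(benzyloxy)phenyl]-3-[2,4-bis(benzyloxy)-6-fluorophenyl]-1,3-dioxopropan-2-yl}chroman-4-one (central CH configurationally labile) | O=C1C[C@@H](c2ccc(OCc3ccccc3)cc2)Oc2c1c(OCc1ccccc1)cc(OCc1ccccc1)c2C(C(=O)c1c(OCc2ccccc2)cc(OCc2ccccc2)cc1F)C(=O)c1ccc(OCc2ccccc2)c(OCc2ccccc2)c1
F4 | step 6 | 5,7-bis(benzyloxy)-8-{2-[2,4-bis(benzyloxy)-6-fluorophenyl]-2-oxoethyl}-4H-chromen-4-one | O=C1C=COc2c1c(OCc1ccccc1)cc(OCc1ccccc1)c2CC(=O)c1c(OCc2ccccc2)cc(OCc2ccccc2)cc1F
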